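**Strategy.** The oxolane ring (O1, C2 aryl, C3, C4 carbinol, C5) hides a β-keto ester enol (O1–C2=C3) and an α-sulfonyloxy ketone (C4=O, C5–OTs): its tertiary C4–OH next to the O-bound C5 methylene is the retron of an interrupted Feist–Benary annulation. One catalytic asymmetric operation makes C3–C4 (aldol, sets C4) and O1–C5 (enol O-alkylation), joining the two C6–C3 halves of a lignan monomer. Hydroxyl-directed hydrogenation of C2=C3 then sets C2 and C3. Acid converts part of this bromo monomer into the aryltetralin half (C2 cation, Friedel–Crafts), and a Suzuki coupling of the two monomers makes the biaryl bond.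

Key step: step 4

Assumption: compounds 1 and 4 are taken as catalogue chemicals, and in step 4 whichever catalyst pseudoenantiomer delivers the (4S) carbinol is used.

**Step 1**
Reactants: 1 methyl 3-bromo-4-hydroxy-5-methoxybenzoate
Product: 2 methyl 4-(benzyloxy)-3-bromo-5-methoxybenzoate
Conditions: BnBr, K2CO3, DMF, 60 °C
Reagents that add atoms: benzyl bromide, BrCc1ccccc1
Why: Williamson etherification, in which the acidic 2-bromo-6-methoxyphenoxide is O-alkylated by benzyl bromide under carbonate conditions that leave the methyl ester untouched.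

**Step 2**
Reactants: 2 methyl 4-(benzyloxy)-3-bromo-5-methoxybenzoate
Product: 3 methyl 3-[4-(benzyloxy)-3-bromo-5-methoxyphenyl]-3-oxopropanoate
Conditions: MeOAc, LiN(SiMe3)2 (3 equiv), THF, −78 → 0 °C; then cold 1 M HCl
Reagents that add atoms: methyl acetate, COC(C)=O
Why: Crossed Claisen condensation, in which the lithium enolate of methyl acetate acylates the non-enolizable aryl ester and excess amide base drives the equilibrium by deprotonating the β-keto ester, while identical methoxy groups in both esters prevent ester scrambling and the aryl bromide is inert to the hindered amide at low temperature.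

**Step 3**
Reactants: 4 2-[4-(benzyloxy)-3-methoxyphenyl]acetic acid
Product: 7 3-[4-(benzyloxy)-3-methoxyphenyl]-2-oxopropyl 4-methylbenzenesulfonate, via acid chloride 5 (not isolated), via diazoketone 6 (not isolated)
Conditions: (COCl)2, DMF (cat.), CH2Cl2, 0 °C → rt; then Me3SiCHN2, THF–MeCN, 0 °C; then anhydrous TsOH, CH2Cl2, 0 °C → rt
Reagents that add atoms: trimethylsilyldiazomethane, C[Si](C)(C)C=[N+]=[N-]; p-toluenesulfonic acid, Cc1ccc(S(=O)(=O)O)cc1; oxalyl chloride, O=C(Cl)C(=O)Cl (chlorine of 5 only)
Why: Acid chloride formation, C-acylation of trimethylsilyldiazomethane (the diazoketone stage of the Arndt–Eistert sequence) and protonation of the diazoketone by the sulfonic acid with displacement of dinitrogen by tosylate are each standard and should give the α-sulfonyloxy ketone without touching the benzyl ether.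

**Step 4**
Reactants: 3 methyl 3-[4-(benzyloxy)-3-bromo-5-methoxyphenyl]-3-oxopropanoate; 7 3-[4-(benzyloxy)-3-methoxyphenyl]-2-oxopropyl 4-methylbenzenesulfonate
Product: 9 methyl (4S)-2-[4-(benzyloxy)-3-bromo-5-methoxyphenyl]-4-{[4-(benzyloxy)-3-methoxyphenyl]methyl}-4-hydroxy-4,5-dihydrofuran-3-carboxylate, via aldol adduct 8 (not isolated)
Conditions: (DHQ)2PYR or (DHQD)2PYR (hydroquinine or hydroquinidine 2,5-diphenyl-4,6-pyrimidinediyl diether, 10 mol %, pseudoenantiomer chosen for the 4S configuration of 9), 1,8-bis(dimethylamino)naphthalene (1.1 equiv), THF, −40 → 0 °C; chromatography on Et3N-deactivated silica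
Reagents that add atoms: none
Why: The amine base ionizes only the β-keto ester 3, whose enolate adds through C3 to the ketone carbon of 7 (aldol, C3–C4) inside the ion pair with the protonated cinchona alkaloid, after which the re-formed enol oxygen of the aryl ketone displaces tosylate at C5 (O1–C5) and the C4–OH is kept because no acid is present. The closest known reaction type is the cinchona-catalysed asymmetric interrupted Feist–Benary reaction of 1,3-dicarbonyl compounds with bromopyruvates and α-tosyloxy aryl ketones. The only ring closed, the 4,5-dihydrofuran, closes by 5-exo-tet O-alkylation of the enol. C4 is the only stereocentre formed and is set by the catalyst, which shields one face of the ketone in the hydrogen-bonded ammonium enolate complex, while the C3 centre of adduct 8 is erased on enolization. The step needs carbonyl addition to outrun direct SN2 C-alkylation at C5 and needs the enol oxygen, not the C4 oxygen, to close the ring: the hard tosylate is a poor partner for the soft enolate carbon, and the weak base leaves the tertiary alcohol of 8 un-ionized so no epoxide should form. The benzylic α-protons of 7 are several pK units less acidic than those of 3, so self-condensation of 7 should not compete.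

**Step 5**
Reactants: 9 methyl (4S)-2-[4-(benzyloxy)-3-bromo-5-methoxyphenyl]-4-{[4-(benzyloxy)-3-methoxyphenyl]methyl}-4-hydroxy-4,5-dihydrofuran-3-carboxylate
Product: 10 methyl (2R,3R,4S)-2-[4-(benzyloxy)-3-bromo-5-methoxyphenyl]-4-{[4-(benzyloxy)-3-methoxyphenyl]methyl}-4-hydroxyoxolane-3-carboxylate
Conditions: H2 (50 bar), [Ir(cod)(PCy3)(py)]PF6 (10 mol %), CH2Cl2, rt
Reagents that add atoms: none
Why: Hydroxyl-directed homogeneous hydrogenation, in which the tertiary C4–OH binds the cationic iridium centre so that both hydrogens reach C2=C3 from the hydroxyl face (also the less hindered face), one syn addition thereby setting C2 and C3 with aryl and ester cis to each other and to the C4 arylmethyl group, and this catalyst class reduces tetrasubstituted alkenes without cleaving aryl bromides or benzyl ethers.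

**Step 6**
Reactants: 10 methyl (2R,3R,4S)-2-[4-(benzyloxy)-3-bromo-5-methoxyphenyl]-4-{[4-(benzyloxy)-3-methoxyphenyl]methyl}-4-hydroxyoxolane-3-carboxylate
Product: 11 (3S,4R,5R)-5-[4-(benzyloxy)-3-bromo-5-methoxyphenyl]-3-{[4-(benzyloxy)-3-methoxyphenyl]methyl}-4-(hydroxymethyl)oxolan-3-ol
Conditions: i-Bu2AlH (4 equiv), CH2Cl2, −78 → 0 °C; aq. potassium sodium tartrate
Reagents that add atoms: none
Why: Aluminium hydride reduction of the ester to the primary alcohol at low temperature under non-basic conditions, so the epimerizable, contra-thermodynamic C3 centre should be carried through unchanged and the aryl bromide is not reduced.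

**Step 7**
Reactants: 11 (3S,4R,5R)-5-[4-(benzyloxy)-3-bromo-5-methoxyphenyl]-3-{[4-(benzyloxy)-3-methoxyphenyl]methyl}-4-(hydroxymethyl)oxolan-3-ol
Product: 12 (2S,3S,4S)-6-(benzyloxy)-4-[4-(benzyloxy)-3-bromo-5-methoxyphenyl]-2,3-bis(hydroxymethyl)-7-methoxy-1,2,3,4-tetrahydronaphthalen-2-ol
Conditions: CF3CO2H (10 equiv), CH2Cl2, 0 °C → rt; NaHCO3, MeOH–H2O work-up
Reagents that add atoms: none
Why: Acid ionizes the benzylic C2–O1 bond to a para-alkoxybenzyl cation that is captured irreversibly by the arylmethyl ring at its position para to methoxy (intramolecular Friedel–Crafts alkylation closing a 6-membered ring, the known acid isomerization of 2-aryl-4-benzyloxolane lignans to aryltetralins), the new benzylic centre forming trans to the adjacent CH2OH because the aryl group is pseudo-equatorial in the half-chair transition state, while reversible re-closure to the oxolane only recycles the cation.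

**Step 8**
Reactants: 11 (3S,4R,5R)-5-[4-(benzyloxy)-3-bromo-5-methoxyphenyl]-3-{[4-(benzyloxy)-3-methoxyphenyl]methyl}-4-(hydroxymethyl)oxolan-3-ol; 12 (2S,3S,4S)-6-(benzyloxy)-4-[4-(benzyloxy)-3-bromo-5-methoxyphenyl]-2,3-bis(hydroxymethyl)-7-methoxy-1,2,3,4-tetrahydronaphthalen-2-ol
Product: 14 tetra-O-benzyl biaryl (oxolane unit of 11 joined to tetralin unit of 12 at the two former C–Br carbons), via pinacol boronate 13 (not isolated)
Conditions: 11 (1.2 equiv), B2pin2, Pd(dppf)Cl2 (5 mol %), KOAc, 1,4-dioxane, 90 °C; then 12, Pd(OAc)2/SPhos (5/10 mol %), K3PO4, H2O, 90 °C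
Reagents that add atoms: bis(pinacolato)diboron, CC1(C)OB(B2OC(C)(C)C(C)(C)O2)OC1(C)C (boryl group of 13 only)
Why: Miyaura borylation of 11 followed in the same flask by Suzuki–Miyaura coupling with 12, the borylation being run to completion before 12 and aqueous phosphate are added so that only the unsymmetrical biaryl can form, with a dialkylbiarylphosphine for the two ortho-benzyloxy groups, free hydroxyls tolerated and no stereocentre involved.

**Step 9**
Reactants: 14 tetra-O-benzyl biaryl
Product: 15 (2S,3S,4S)-4-{4-hydroxy-3-[2-hydroxy-5-[(2R,3R,4S)-4-hydroxy-4-[(4-hydroxy-3-methoxyphenyl)methyl]-3-(hydroxymethyl)oxolan-2-yl]-3-methoxyphenyl]-5-methoxyphenyl}-2,3-bis(hydroxymethyl)-7-methoxy-1,2,3,4-tetrahydronaphthalene-2,6-diol (CNP0344108.1)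
Conditions: H2 (1 atm), Pd/C (10 %), EtOAc–MeOH, rt
Reagents that add atoms: none
Why: Hydrogenolysis of the four benzyl aryl ethers over palladium on carbon in a neutral solvent at atmospheric pressure is much faster than cleavage of the benzylic C2–O1 bond of the oxolane, so stopping at the uptake of four equivalents should give the tetraphenol with all six stereocentres intact.

**Compound list**

1 | methyl 3-bromo-4-hydroxy-5-methoxybenzoate (methyl 5-bromovanillate) | COC(=O)c1cc(OC)c(O)c(Br)c1 | starting material
2 | methyl 4-(benzyloxy)-3-bromo-5-methoxybenzoate | COC(=O)c1cc(OC)c(OCc2ccccc2)c(Br)c1 | intermediate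
3 | methyl 3-[4-(benzyloxy)-3-bromo-5-methoxyphenyl]-3-oxopropanoate | COC(=O)CC(=O)c1cc(OC)c(OCc2ccccc2)c(Br)c1 | intermediate
4 | 2-[4-(benzyloxy)-3-methoxyphenyl]acetic acid | COc1cc(CC(=O)O)ccc1OCc1ccccc1 | starting material
5 | 2-[4-(benzyloxy)-3-methoxyphenyl]acetyl chloride | COc1cc(CC(=O)Cl)ccc1OCc1ccccc1 | intermediate (not isolated)
6 | 1-[4-(benzyloxy)-3-methoxyphenyl]-3-diazopropan-2-one | COc1cc(CC(=O)C=[N+]=[N-])ccc1OCc1ccccc1 | intermediate (not isolated)
7 | 3-[4-(benzyloxy)-3-methoxyphenyl]-2-oxopropyl 4-methylbenzenesulfonate | COc1cc(CC(=O)COS(=O)(=O)c2ccc(C)cc2)ccc1OCc1ccccc1 | intermediate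
8 | methyl (3S)-2-[4-(benzyloxy)-3-bromo-5-methoxybenzoyl]-3-{[4-(benzyloxy)-3-methoxyphenyl]methyl}-3-hydroxy-4-[(4-methylbenzenesulfonyl)oxy]butanoate (C2 unassigned, enolizable) | COc1cc(C[C@@](C(C(=O)c2cc(OC)c(OCc3ccccc3)c(Br)c2)C(=O)OC)(O)COS(=O)(=O)c2ccc(C)cc2)ccc1OCc1ccccc1 | intermediate (not isolated)
9 | methyl (4S)-2-[4-(benzyloxy)-3-bromo-5-methoxyphenyl]-4-{[4-(benzyloxy)-3-methoxyphenyl]methyl}-4-hydroxy-4,5-dihydrofuran-3-carboxylate | COc1cc(C[C@@]2(O)COC(c3cc(OC)c(OCc4ccccc4)c(Br)c3)=C2C(=O)OC)ccc1OCc1ccccc1 | intermediate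
10 | methyl (2R,3R,4S)-2-[4-(benzyloxy)-3-bromo-5-methoxyphenyl]-4-{[4-(benzyloxy)-3-methoxyphenyl]methyl}-4-hydroxyoxolane-3-carboxylate (aryl, ester and arylmethyl all cis, OH trans) | COc1cc(C[C@@]2(O)CO[C@@H](c3cc(OC)c(OCc4ccccc4)c(Br)c3)[C@H]2C(=O)OC)ccc1OCc1ccccc1 | intermediate
11 | (3S,4R,5R)-5-[4-(benzyloxy)-3-bromo-5-methoxyphenyl]-3-{[4-(benzyloxy)-3-methoxyphenyl]methyl}-4-(hydroxymethyl)oxolan-3-ol | COc1cc(C[C@@]2(O)CO[C@@H](c3cc(OC)c(OCc4ccccc4)c(Br)c3)[C@H]2CO)ccc1OCc1ccccc1 | intermediate
12 | (2S,3S,4S)-6-(benzyloxy)-4-[4-(benzyloxy)-3-bromo-5-methoxyphenyl]-2,3-bis(hydroxymethyl)-7-methoxy-1,2,3,4-tetrahydronaphthalen-2-ol | COc1cc([C@H]2c3cc(OCc4ccccc4)c(OC)cc3C[C@@](O)(CO)[C@@H]2CO)cc(Br)c1OCc1ccccc1 | intermediate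
13 | pinacol boronate of 11 (Bpin in place of Br) | COc1cc(C[C@@]2(O)CO[C@@H](c3cc(OC)c(OCc4ccccc4)c(B4OC(C)(C)C(C)(C)O4)c3)[C@H]2CO)ccc1OCc1ccccc1 | intermediate (not isolated)
14 | tetra-O-benzyl ether of 15 | COc1cc(C[C@@]2(O)CO[C@@H](c3cc(OC)c(OCc4ccccc4)c(-c4cc([C@H]5c6cc(OCc7ccccc7)c(OC)cc6C[C@@](O)(CO)[C@@H]5CO)cc(OC)c4OCc4ccccc4)c3)[C@H]2CO)ccc1OCc1ccccc1 | intermediate
15 | CNP0344108.1 (name as in step 9) | COc1cc(C[C@@]2(O)CO[C@@H](c3cc(OC)c(O)c(-c4cc([C@H]5c6cc(O)c(OC)cc6C[C@@](O)(CO)[C@@H]5CO)cc(OC)c4O)c3)[C@H]2CO)ccc1O | target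

**Count.** Total steps: 9. Longest linear sequence: 8 steps (1, 2, 4, 5, 6, 7, 8, 9).

**Steps most likely to fail**

Step 4. The catalyst may discriminate poorly between the faces of a non-activated, enolizable ketone, and direct C-alkylation at the CH2OTs carbon may compete with the aldol. The fallback sets out from 3 and 7. An achiral amine base (DABCO, THF, rt) should give the racemic dihydrofuran F1 by the classical interrupted Feist–Benary reaction. Preparative chromatography on a polysaccharide chiral stationary phase (supercritical CO2/MeOH, neutral) then separates 9 from its (4R)-enantiomer F2, which is discarded. The route is rejoined at 9.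

Step 5. The tetrasubstituted push–pull alkene may not turn over, or the acidic iridium hydride may promote loss of water from C4/C5 and aromatization to the furan. The fallback sets out from 9 and changes the element of stereocontrol. Heterogeneous syn addition on a platinum surface (PtO2, H2, 3 atm, EtOAc) places the alkene on the metal by its less hindered face, opposite the C4 arylmethyl group, so no hydroxyl coordination is needed; platinum is the metal least prone to cleave aryl bromides and benzyl ethers. This fallback makes no new compound (F0) and comes back at 10.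

Step 8. Incomplete borylation would let the two bromides scramble into homo-coupled biaryls, and the ortho-alkoxy arylboronate may protodeboronate. The fallback sets out from 11 and removes the need for cross-selectivity. Reductive homocoupling (NiCl2(PPh3)2, Zn, Et4NI, THF, 50 °C) should give the C2-symmetric bis-oxolane dimer F3. Treatment with CF3CO2H in CH2Cl2 at 0 °C, stopped at partial conversion, then closes one aryltetralin. Because the two oxolane units of F3 are homotopic, only one mono-cyclized product can form, and unchanged F3 is recovered and resubmitted. The route is rejoined at 14.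

**Further compounds**

F1 | step 4 | racemic methyl 2-[4-(benzyloxy)-3-bromo-5-methoxyphenyl]-4-{[4-(benzyloxy)-3-methoxyphenyl]methyl}-4-hydroxy-4,5-dihydrofuran-3-carboxylate | COc1cc(CC2(O)COC(c3cc(OC)c(OCc4ccccc4)c(Br)c3)=C2C(=O)OC)ccc1OCc1ccccc1
F2 | step 4 | (4R)-enantiomer of 9 | COc1cc(C[C@]2(O)COC(c3cc(OC)c(OCc4ccccc4)c(Br)c3)=C2C(=O)OC)ccc1OCc1ccccc1
F0 | step 5 | none | none
F3 | step 8 | C2-symmetric 5,5'-biaryl dimer of debrominated 11 (both halves (3S,4R,5R)-oxolane, four benzyl ethers) | COc1cc(C[C@@]2(O)CO[C@@H](c3cc(OC)c(OCc4ccccc4)c(-c4cc([C@@H]5OC[C@](O)(Cc6ccc(OCc7ccccc7)c(OC)c6)[C@@H]5CO)cc(OC)c4OCc4ccccc4)c3)[C@H]2CO)ccc1OCc1ccccc1
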